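The runs come from a simulation on assumed constants; noise was put on by code.

1. I charge the next flask with Jj at teal's 0.150 M, the lowest on the list, if the runs show that more Jj buys nothing.

| flask | Ja | Jd | Jj | Jb | Jk | remark | time |
|---|---|---|---|---|---|---|---|
| Tuesday's | 0.10 M | 0.095 M | 0.17 M | 15 mM | 0.13 mM | run made earlier |  |
| Wednesday's | 0.10 M | 0.095 M | 0.38 M | 15 mM | 0.13 mM | run made earlier |  |
| teal | 0.10 M | 0.0950 M | 0.150 M | 15 mM | 0.13 mM |  | 3.0 h |
| grey | 0.10 M | 0.0950 M | 0.220 M | 15 mM | 0.13 mM |  | 3.0 h |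
| amber | 0.10 M | 0.0950 M | 0.340 M | 15 mM | 0.13 mM |  | 3.0 h |

| run | time / min | Ja / % | Jn / % |
|---|---|---|---|
| Tuesday's | 10.0 | 92.1 | 6.2 |
| Tuesday's | 20.0 | 84.7 | 13.7 |
| Tuesday's | 40.0 | 74.6 | 24.2 |
| Tuesday's | 60.0 | 65.8 | 31.5 |
| Tuesday's | 120 | 47.7 | 44.1 |
| Wednesday's | 10.0 | 91.6 | 6.5 |
| Wednesday's | 20.0 | 85.8 | 14.3 |
| Wednesday's | 40.0 | 73.4 | 22.8 |
| Wednesday's | 60.0 | 64.1 | 31.0 |
| Wednesday's | 120 | 48.0 | 44.4 |

(each reading ± 0.5 percentage points)



- part of the Ja that has reacted at the end, teal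
- part of the Ja that has reacted at the end, grey
- part of the Ja that has reacted at the end, amber
- what raising the concentration of Jj from its lowest to its highest value here does to the part of the Ja that has reacted (changes below 5 percentage points count as none) (no change / it falls / it rises)

2. Tuesday's run has 0.17 M of Jj and Wednesday's has 0.38 M. At 120 min, Ja stands at 47.7% and 48.0%. The gap of 0.3 percentage points is less than the margin of 5 points, and each reading carries 0.5 points.

3. The yield needs a second reading. Pooling both runs at 120 min, Jn formed over Ja lost is 0.849. I call this s, the Jn share, the Jn formed per Ja lost; the usual term is selectivity. Read singly, it is 0.843 on Tuesday and 0.854 on Wednesday.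

4. The forecast gives 62% for teal, 62% for grey and 62% for amber, with the trend no change, “so I treat all three flasks alike”.

5. My own step puts that reacted part through s, which gives 52.6% of Jn at the end. At 60.0 min the pooled share was 0.892, higher than s. Going round once more, I expect s to slip further, so I read that Jn as an upper figure. The decision stands: teal's Jj.

6. The flasks give:

    2 Jf → Jg (k = 6.00 × 10⁶ M⁻¹ s⁻¹)
    Jb → 2 Jc (k = 0.00280 min⁻¹)
    Jd + Je ⇌ Jn + Jf (K = 0.510, k = 56000 M⁻¹ min⁻¹)
    Jj + Jp → Jr (k = 2.80 M⁻¹ min⁻¹)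
    Jf + Jk → Js (k = 1.40 × 10⁶ M⁻¹ s⁻¹)
    2 Je → Jh (k = 2.00 × 10⁷ M⁻¹ s⁻¹)
    Jd + Jp ⇌ Jq, settled at all times (K = 5.70 M⁻¹)
    Ja + Jf → Jp + Je (k = 58000 M⁻¹ min⁻¹)
    Ja + Jc → Jm + Je (k = 19000 M⁻¹ s⁻¹)

Teal, grey and amber reach 62.7%, 62.8% and 62.8%, and the Jj span moves the reacted part by 0.054 points, less than the margin, so the trend is no change. Grey holds 51.9% of Jn, so s there is 0.826. In a neighbour flask, which is grey with 0.060 M of Ja, s from the runs expects 70.6% of Jn against 67.0% found. In grey, Je, the first chain carrier, goes on with Jd (forward rate alone) 9.5 times as fast as it pairs to Jh at 0.764 h. By 3.00 h grey's ratio is 7.0.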